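| flask | free monomer | initiator | remark | time |
|---|---|---|---|---|
| Sunday's | 1.0 mM | 2.0 µM | a single well-mixed tank run continuously and read at steady state, 4.0 min in it on average |  |
| Tuesday's | 1.0 mM (fed, over 2.00 min) | 2.0 µM | a stirred flask in which free monomer is dosed at a steady rate over 2.00 min without added volume, worked up at 4.0 min | 4.0 min |
| Saturday's | 1.0 mM | 2.0 µM | a closed flask charged with all of it at once and left for 4.0 min | 4.0 min |

1. the set-up with the highest amount of monomer in chains at the outlet or at the end, in percent of the free monomer put in ("none" if the first two lie within 2 percentage points) (Sunday's / Tuesday's / Saturday's / none)
2. amount of monomer in chains at the outlet or at the end, in percent of the free monomer put in, Sunday's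
3. amount of monomer in chains at the outlet or at the end, in percent of the free monomer put in, Tuesday's
4. amount of monomer in chains at the outlet or at the end, in percent of the free monomer put in, Saturday's

- the stated concentrations are those of everything mixed, before any reaction; amounts are the same in each set-up
- the feed brings no volume worth counting
- run time (Tuesday's): 4.0 min

You charge 500 parts of free monomer for each part of initiator. A living end is made when free monomer meets initiator. Each living end then adds free monomer to its chain, while initiator can also die unused.

I reckon Saturday's closed flask by hand and write free monomer as a fraction of its charge. At the start, initiator is captured at 0.0920 s⁻¹ and dies at 0.021 s⁻¹, so the capture share is 81.4%. At these rates initiator lasts 8.85 s on average, which is far shorter than the run, and as a rough step I hold free monomer at its charge for that stretch.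

The curve of monomer in chains starts at a slope of 0.0110 min⁻¹ of the charge. Its knee comes near 8.85 s. After that, free monomer falls pseudo-first-order, by a fixed share of 1.47 min⁻¹, which is much steeper than the start. Half the charge is in chains at about 0.620 min, and the curve then bends towards the whole charge.

Integrating that one rate gives 5.65. This is the growth count, the fixed share times the time it acts. In this closed flask it is the natural logarithm of how far free monomer has fallen. Saturday's flask should therefore end at 99.6%. I do not reckon the other two set-ups.

The forecast gives 76.8% for Sunday's, 88% for Tuesday's and 99.6% for Saturday's, and picks Saturday's. On the tank it says: “the steady-state tank runs at low monomer with washout and a broad residence-time spread”.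

The run gives 76.8%, 87.9% and 99.6% in that order, so Saturday's leads, as the forecast said.

    free monomer + initiator → living end + monomer in chains (k1 = 92 M⁻¹ s⁻¹)
    free monomer + living end → monomer in chains + living end, rate k2*[living end]*[free monomer] (k2 = 15000 M⁻¹ s⁻¹)
    initiator → spent initiator (k3 = 0.021 s⁻¹)

In Sunday's tank, free monomer stands at 23.2% of its charge, so initiator is captured at 0.0214 s⁻¹, about level with its death at 0.021 s⁻¹. In Saturday's flask, capture started at 0.0920 s⁻¹, well above that death rate. With washout at 0.00417 s⁻¹ counted, Sunday's capture share is 45.9% and its growth count over the 4.0 min on average is 3.30. In Sunday's tank, one over one plus that count gives free monomer at 23.2% of the charge, the same level this reckoning started from.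

The numbers were set for the occasion; the result is computed.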